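**Two runs.** The noon and autumn runs, at 0.010 M and 0.015 M of substrate with 0.20 mM of catalyst, differed by at most 0.8 percentage points in any reading. I therefore put the flask, at 0.020 M and the same catalyst, on their common percent curve.

| setting | noon | autumn | flask |
|---|---|---|---|
| substrate | 0.010 M | 0.015 M | 0.020 M |
| catalyst | 0.20 mM | 0.20 mM | 0.20 mM |
| remark | run made earlier | run made earlier |  |
| time |  |  | 25 min |

- noon (time / min: target / %, substrate / %): 6.00: 24.4, 66.0; 8.00: 29.3, 59.5; 10.0: 32.6, 53.9; 12.0: 35.2, 49.6; 15.0: 38.4, 44.3
- autumn (time / min: target / %, substrate / %): 6.00: 24.5, 66.1; 8.00: 29.2, 59.2; 10.0: 32.6, 54.2; 12.0: 35.7, 49.1; 15.0: 39.2, 44.5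

(each reading ± 0.3 percentage points)



* when, up to 25 min, the flask holds most target
* the amount of target, in percent of the substrate charged, at that time
* the first time at which target reaches 31%, in the same percent, in min

**Closing rate.** Averaged over both runs, substrate fell 34 points in the first 6.00 min and 17 points in the next, a ratio of 0.492. An exponential approach to a plateau keeps that ratio over equal steps. So I defined the closing rate λ, the relaxation rate at which substrate's distance from its plateau shrinks, as the logarithm of the inverse ratio over the step: 0.118 min⁻¹. The same ratio puts the plateau at A∞ = 33.2%.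

**Chain.** For the flask at 25 min I reckoned substrate at 36.7%, of which 3.5 points was gap to the plateau. The share f of lost substrate found as target read 0.698 at 15.0 min. Holding f at that reading, I reckoned the flask's target still climbing at 25 min, with 44.2% there. Interpolating the averaged readings put 31% at 9.04 min.

**Weak link.** The exponential shape was assumed, so I tested it on the 15.0 min readings, which λ had not used. It gave 44.5% against 44.3% and 44.5%.

**The forecast.** It gave 25 min, 42.5% and 9 min, taking the falling apparent constant as something “which fits a dying catalyst”. My reckoned target stood 1.7 points above its best.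

**Result.** The flask gave 25.0 min, 44.1% and 9.01 min. At 25.0 min it held substrate at 36.7% against my 36.7%, and catalyst at 100%.

    substrate + catalyst ⇌ target + catalyst, rate k1*[substrate]*[catalyst] forward; the back reaction follows from the equilibrium constant (K = 1.40, k = 6.40 L mol⁻¹ s⁻¹)
    target ⇌ isomer of the product (K = 0.440, k = 0.00590 s⁻¹)
    isomer of the product ⇌ substrate (k = 7.00 × 10⁻⁵ s⁻¹)

**Less catalyst.** A lower catalyst charge took target off the forecast's 42.5% in one neighbouring flask. For the neighbouring flask with 8.0 × 10⁻⁵ M of catalyst, I scaled λ with catalyst to 0.0473 min⁻¹, holding A∞ and f. At 25 min that gave substrate 53.7% and target 32.3%. At 25 min the neighbouring flask held substrate 52.5% and target 33.2%.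

Readings and results come from a simulation with constants of no real substance.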